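Follow the partner left over once each substrate has taken its first one, and reckon with the fraction of mono adduct left, not the fraction made.

| flask | substrate | coupling partner | remark | time |
|---|---|---|---|---|
| winter | 15 mM | 1.5 equiv | run made earlier |  |
| dusk | 20 mM | 1.5 equiv | run made earlier |  |
| alder | 10 mM | 1.50 equiv |  | 40 min |
| birch | 10 mM | 0.800 equiv |  | 40 min |
| cedar | 10 mM | 2.50 equiv |  | 40 min |

- winter (time / min: mono adduct / %, substrate / %): 2.00: 49, 41; 4.00: 54, 22; 6.00: 57, 15; 8.00: 56, 6; 10.0: 51, 8; 12.0: 53, 6; 15.0: 50, 6
- dusk (time / min: mono adduct / %, substrate / %): 0.833: 41, 53; 2.00: 54, 31; 4.00: 58, 17; 6.00: 57, 15; 8.00: 53, 4; 12.0: 48, 5; 15.0: 51, 5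

(standard deviation of a reading: 2 percentage points)

- the analysis behind the earlier runs scatters by 2 percentage points, standard deviation
- reactions considered so far: substrate + coupling partner -> mono adduct; mono adduct <-> isomer of the product; coupling partner + bis adduct -> triple product; coupling partner + triple product <-> tetra adduct; coupling partner + mono adduct -> bis adduct

1. which of these holds the largest part of the substrate at the end of alder (bis adduct / substrate / triple product / mono adduct / tetra adduct)
2. which of these holds the largest part of the substrate at the end of birch (bis adduct / substrate / triple product / mono adduct / tetra adduct)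
3. which of these holds the largest part of the substrate at the end of cedar (bis adduct / substrate / triple product / mono adduct / tetra adduct)
4. mono adduct at the end of cedar, in percent of the substrate charged

In cedar 15.0 mM is the spare partner, what is charged beyond one per substrate. Dusk's first reading, 53 % substrate left, gives me a starting pace for cedar's substrate of 0.753 min⁻¹, a half-life of 0.920 min, short against the 40 min allowed. At the top of the mono curve, making equals using, and using means the second addition plus the step to the isomer, so substrate over mono there, averaged over winter and dusk, reads 0.278: while isomer is still forming, this is a high reading of the selectivity factor, second addition against first, and not the factor itself.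

Taking that high reading as it stands, I put the starting loss of mono adduct by second addition in cedar at 0.126 min⁻¹. Each mono adduct that moves on takes one partner, so if every one moved on, the spare in my reckoning falls to 5.00 mM, a slowing by a factor 3.00, to 0.0419 min⁻¹. Over the time allowed, I reckon the fraction left at 0.656 % at the fast pace and 18.7 % at the slow one. The partner remaining in that reckoning is half of the substrate charged, so I expect bis adduct to lead triple product in cedar. Alder's spare is 5.00 mM and birch has 8.00 mM of partner for 10 mM of substrate, so I expect mono adduct to lead in both.

The forecast says mono adduct for alder, mono adduct for birch, triple product for cedar and 18 % mono adduct in cedar: “so triple is narrowly ahead, with some uncertainty”.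

    substrate + coupling partner → mono adduct (k = 28.9 M⁻¹ min⁻¹)
    mono adduct ⇌ isomer of the product (K = 0.310, k = 0.0730 min⁻¹)
    coupling partner + bis adduct → triple product (k = 0.842 M⁻¹ min⁻¹)
    coupling partner + triple product ⇌ tetra adduct (K = 84.3 M⁻¹, k = 22.7 M⁻¹ min⁻¹)
    coupling partner + mono adduct → bis adduct (k = 5.67 M⁻¹ min⁻¹)

Alder ends led by mono adduct at 46.0 %, birch by mono adduct at 48.2 %, and cedar by bis adduct at 64.3 %, with 8.81 % triple product and 17.0 % mono adduct. In cedar, with partner as charged, mono adduct's half-life by its step to bis adduct is 4.9 min, shorter than bis adduct's 33 min by its step to triple product. Cedar, with its spare of 15.0 mM, still holds 5.62 mM of free partner at the end. The neighbour charged with 4.20 equiv has a spare of 32.0 mM, twice cedar's, and ends with 2.37 % mono adduct.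

The numbers in the tables are calculated with constants of no real substance; the scatter is artificial.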